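Locants: ring A = C1 (ester C=O), C2 (ether O), C3 (CO2H), C4 (OH), C5 (H), C6 (CH3); ring B = C1' (ester O), C2' (CH2OH), C3' (OH), C4' (lactone C=O), C5' (lactone CH2O), C6' (ether O); in phthalide numbering these ring B atoms are C5, C6, C7, C7a, C3a, C4.
Cuts: first the aryl ether bond O(C2)–C6' of the seven-membered ring, then the depside ester bond C(=O)–O(C1'). This leaves a ring A salicylic acid and a ring B phthalide diol that share one C9 skeleton.
Enabling feature: on ring B the free C3'-OH stands para to C6', so ring B of the target is a hydroquinone mono-aryl ether. In the depside C6' is the only C–H of ring B. Two-electron oxidation of the C3' phenol makes that carbon electrophilic while the ester on neighbouring C1' holds the ring A C2-OH over it, so no halogen or metal handle is needed.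
Forward: ring A acid from symmetric 2,6-dihydroxy-4-methylbenzoic acid (steps 1-3); ring B from methyl atrarate by double benzylic bromination, the γ-lactone closing in step 6 (steps 4-7); ester union (step 8); dehydrogenative closure of the central dioxepinone ring (step 9); removal of the helpers Bn and TBS (steps 10-11).
Stereochemistry: the target is achiral; the only sp3 ring carbon created (C6' of a transient dienone) is erased by tautomerisation.

Key step: step 9

Assumption: 2,6-dihydroxy-4-methylbenzoic acid and methyl 2,4-dihydroxy-3,6-dimethylbenzoate (methyl atrarate, a bulk fragrance chemical) are purchased.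

Step 1
Reactants: 1 2,6-dihydroxy-4-methylbenzoic acid
Product: 2 benzyl 2-(benzyloxy)-6-hydroxy-4-methylbenzoate
Conditions: BnBr (2.05 equiv), K2CO3 (2.2 equiv), DMF, rt
Reagents that add atoms: benzyl bromide, BrCc1ccccc1
Why: Carboxylate alkylation and Williamson etherification in one pot should stop at the mono-ether because the remaining OH is hydrogen-bonded to and shielded by the new ester, and this desymmetrises the ring.

Step 2
Reactants: 2 benzyl 2-(benzyloxy)-6-hydroxy-4-methylbenzoate
Product: 3 benzyl 6-(benzyloxy)-3-formyl-2-hydroxy-4-methylbenzoate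
Conditions: MgCl2, Et3N, (CH2O)n, MeCN, reflux; HCl (aq) work-up
Reagents that add atoms: formaldehyde (from paraformaldehyde), C=O
Why: In the Casnati–Skattebøl ortho-formylation the magnesium phenoxide delivers formaldehyde only ortho to the free OH, whose sole open ortho carbon lies between OH and CH3, and a second formaldehyde accepts the hydride that raises the hydroxymethyl stage to the aldehyde.

Step 3
Reactants: 3 benzyl 6-(benzyloxy)-3-formyl-2-hydroxy-4-methylbenzoate
Product: 4 4-(benzyloxy)-3-[(benzyloxy)carbonyl]-2-hydroxy-6-methylbenzoic acid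
Conditions: NaClO2, NaH2PO4, 2-methyl-2-butene, t-BuOH/THF/H2O, 0 °C to rt
Reagents that add atoms: sodium chlorite, [Na+].[O-]Cl=O
Why: The Pinnick oxidation takes a hindered salicylaldehyde to the acid without touching benzyl ether, benzyl ester or phenol, the alkene trapping HOCl before it can chlorinate C5.

Step 4
Reactants: 5 methyl 2,4-dihydroxy-3,6-dimethylbenzoate
Product: 6 methyl 2,4-diacetoxy-3,6-dimethylbenzoate
Conditions: Ac2O, pyridine, DMAP (cat.), rt
Reagents that add atoms: acetic anhydride, CC(=O)OC(C)=O
Why: DMAP-catalysed acetylation caps both phenols, the chelated one included, and lowers the ring electron density so that the next step attacks the methyl groups and not the free ring carbon.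

Step 5
Reactants: 6 methyl 2,4-diacetoxy-3,6-dimethylbenzoate
Product: 7 methyl 2,4-diacetoxy-3,6-bis(bromomethyl)benzoate
Conditions: NBS (2.1 equiv), AIBN (cat.), PhCF3, reflux
Reagents that add atoms: N-bromosuccinimide, O=C1CCC(=O)N1Br
Why: Wohl–Ziegler radical bromination puts one bromine on each benzylic methyl group, a second bromination at these ortho-flanked carbons being slower for steric reasons.

Step 6
Reactants: 7 methyl 2,4-diacetoxy-3,6-bis(bromomethyl)benzoate
Product: 9 5,7-dihydroxy-6-(hydroxymethyl)isobenzofuran-1(3H)-one, via diacetoxy phthalide alcohol 8 (not isolated)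
Conditions: CaCO3, 1,4-dioxane/H2O (1:1), reflux; then NaOH (1 M aq), 0 °C; then HCl (aq) to pH 2
Reagents that add atoms: water, O
Why: Neutral hydrolysis (nucleophilic substitution) of both benzylic bromides is followed by spontaneous lactonisation of the alcohol next to the methyl ester (5-exo-trig) and then by cold saponification of the acetyl groups wherever they may have migrated, acidification re-closing any opened phthalide.

Step 7
Reactants: 9 5,7-dihydroxy-6-(hydroxymethyl)isobenzofuran-1(3H)-one
Product: 10 6-{[(tert-butyldimethylsilyl)oxy]methyl}-5,7-dihydroxyisobenzofuran-1(3H)-one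
Conditions: TBSCl (1.05 equiv), imidazole (2.2 equiv), DMF, 0 °C
Reagents that add atoms: tert-butyldimethylsilyl chloride, CC(C)(C)[Si](C)(C)Cl
Why: Imidazole-promoted silylation is known to favour the primary alcohol of hydroxybenzyl alcohols over the phenol, all the more so here where both phenols are electron-poor and one is chelated, and any aryl silyl ether formed should fall off on aqueous work-up.

Step 8
Reactants: 4 4-(benzyloxy)-3-[(benzyloxy)carbonyl]-2-hydroxy-6-methylbenzoic acid; 10 6-{[(tert-butyldimethylsilyl)oxy]methyl}-5,7-dihydroxyisobenzofuran-1(3H)-one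
Product: 11 depside 6-{[(tert-butyldimethylsilyl)oxy]methyl}-7-hydroxy-1-oxo-1,3-dihydroisobenzofuran-5-yl 4-(benzyloxy)-3-[(benzyloxy)carbonyl]-2-hydroxy-6-methylbenzoate
Conditions: DCC, DMAP (cat.), CH2Cl2, 0 °C to rt
Reagents that add atoms: none
Why: Steglich esterification as practised for para-depsides acylates only the free 5-OH, since the 7-OH of 10 and the 2-OH of 4 are each locked in a hydrogen bond to a neighbouring carbonyl group.

Step 9
Reactants: 11 depside
Product: 14 protected conneotricone (C4-OBn; C3-CO2Bn; C2'-CH2OTBS; C3'-OH free), via aryloxy-iodane 12 (not isolated), via 4H-dienone 13 (not isolated)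
Conditions: PhI(OAc)2 (1.0 equiv, added over 2 h), (CF3)2CHOH/CH2Cl2 (1:1), 4 Å molecular sieves, 0 °C, 2 mM
Reagents that add atoms: none
Why: Proposed new method: ligand exchange of the ring B phenol (C3'-OH) at trivalent iodine gives aryloxy-λ3-iodane 12, whose loss of PhI in the ionising, non-nucleophilic solvent makes C2', C4' and C6' electrophilic, and the tethered ring A C2-OH attacks C6' to give 4H-dienone 13, which tautomerises at once to phenol 14. The closest known reaction types are the hypervalent-iodine para-functionalisation of phenols by oxygen nucleophiles and the oxidative C–O phenol coupling that turns 2,3'-dihydroxybenzophenones into xanthones; closing the depsidone ring from a depside in this way mirrors the presumed biosynthesis but is not established laboratory practice. The seven-membered 1,4-dioxepinone ring closes by O-attack on a trigonal ring carbon (7-exo-trig counted on C5'=C6'), which requires the ester to reach its E rotamer, hence the high dilution and slow addition. No lasting stereocentre arises because the sp3 C6' of 13 is lost on enolisation. Site selectivity (C6' over C2', the only other carbon within reach) rests on C6' being the unsubstituted para position and the only one whose adduct can rearomatise, and selectivity between the two phenols rests on the ring A OH being flanked and hydrogen-bonded by two ester carbonyls and therefore harder to oxidise than the ring B OH with one acceptor and one alkyl neighbour. Further oxidation of the hydroquinone mono-ether 14 should be held back by one equivalent of oxidant, exclusion of water and other nucleophiles, full substitution of ring B, and the weak donor power of the electron-poor, twisted aryloxy group.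

Step 10
Reactants: 14 protected conneotricone
Product: 15 conneotricone C2'-CH2O-TBS ether (free C3-CO2H; free C4-OH)
Conditions: H2 (1 atm), Pd/C (10 %), EtOAc, rt
Reagents that add atoms: none
Why: Catalytic hydrogenolysis cleaves the unhindered PhCH2–O bonds of the aryl benzyl ether and the benzyl ester, whereas the di-ortho-flanked ArCH2–OTBS and phthalide CH2–O bonds on the electron-poor hexasubstituted ring B are shielded from the catalyst surface.

Step 11
Reactants: 15 conneotricone C2'-CH2O-TBS ether
Product: 16 conneotricone
Conditions: HF·pyridine, THF, 0 °C to rt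
Reagents that add atoms: none
Why: Fluoride-driven desilylation under weakly acidic conditions frees the primary alcohol without exposing the aryl ester of the depsidone or the phthalide to base.

Compound list
1 | 2,6-dihydroxy-4-methylbenzoic acid | Cc1cc(O)c(C(=O)O)c(O)c1 | starting material
2 | benzyl 2-(benzyloxy)-6-hydroxy-4-methylbenzoate | Cc1cc(O)c(C(=O)OCc2ccccc2)c(OCc2ccccc2)c1 | intermediate
3 | benzyl 6-(benzyloxy)-3-formyl-2-hydroxy-4-methylbenzoate | Cc1cc(OCc2ccccc2)c(C(=O)OCc2ccccc2)c(O)c1C=O | intermediate
4 | 4-(benzyloxy)-3-[(benzyloxy)carbonyl]-2-hydroxy-6-methylbenzoic acid | Cc1cc(OCc2ccccc2)c(C(=O)OCc2ccccc2)c(O)c1C(=O)O | intermediate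
5 | methyl 2,4-dihydroxy-3,6-dimethylbenzoate (methyl atrarate) | COC(=O)c1c(C)cc(O)c(C)c1O | starting material
6 | methyl 2,4-diacetoxy-3,6-dimethylbenzoate | COC(=O)c1c(C)cc(OC(C)=O)c(C)c1OC(C)=O | intermediate
7 | methyl 2,4-diacetoxy-3,6-bis(bromomethyl)benzoate | COC(=O)c1c(CBr)cc(OC(C)=O)c(CBr)c1OC(C)=O | intermediate
8 | 5,7-diacetoxy-6-(hydroxymethyl)isobenzofuran-1(3H)-one (not isolated) | CC(=O)Oc1cc2c(c(OC(C)=O)c1CO)C(=O)OC2 | intermediate
9 | 5,7-dihydroxy-6-(hydroxymethyl)isobenzofuran-1(3H)-one | O=C1OCc2cc(O)c(CO)c(O)c21 | intermediate
10 | 6-{[(tert-butyldimethylsilyl)oxy]methyl}-5,7-dihydroxyisobenzofuran-1(3H)-one | O=C1OCc2cc(O)c(CO[Si](C)(C)C(C)(C)C)c(O)c21 | intermediate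
11 | depside: ester of acid 4 with the 5-OH of 10 | Cc1cc(OCc2ccccc2)c(C(=O)OCc2ccccc2)c(O)c1C(=O)Oc1cc2c(c(O)c1CO[Si](C)(C)C(C)(C)C)C(=O)OC2 | intermediate
12 | aryloxy-iodane: depside 11 bound through its C3'-O to I(Ph)(OAc) (not isolated) | Cc1cc(OCc2ccccc2)c(C(=O)OCc2ccccc2)c(O)c1C(=O)Oc1cc2c(c(OI(OC(C)=O)c3ccccc3)c1CO[Si](C)(C)C(C)(C)C)C(=O)OC2 | intermediate
13 | 4H-dienone: cyclohexa-2,5-dienone tautomer of 14 (C3'=O; C6' sp3 with H and the ring A oxygen; racemic, not isolated) | Cc1cc(OCc4ccccc4)c(C(=O)OCc4ccccc4)c2c1C(=O)OC1=C(CO[Si](C)(C)C(C)(C)C)C(=O)C3=C(COC3=O)C1O2 | intermediate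
14 | protected conneotricone (C4-OBn; C3-CO2Bn; C2'-CH2OTBS; C3'-OH free) | Cc1cc(OCc4ccccc4)c(C(=O)OCc4ccccc4)c2c1C(=O)Oc1c(CO[Si](C)(C)C(C)(C)C)c(O)c3c(c1O2)COC3=O | intermediate
15 | conneotricone C2'-CH2O-TBS ether | Cc1cc(O)c(C(=O)O)c2c1C(=O)Oc1c(CO[Si](C)(C)C(C)(C)C)c(O)c3c(c1O2)COC3=O | intermediate
16 | conneotricone | Cc1cc(O)c(C(=O)O)c2c1C(=O)Oc1c(CO)c(O)c3c(c1O2)COC3=O | target

Total step count: 11. Longest linear sequence: 8 steps (from 5 through steps 4-11 to 16).

Steps most likely to fail

Step 9. The seven-ring closure may be too slow against the Z preference of the aryl ester. The oxidised ring B could then be captured by acetate, or the product phenol could be oxidised further. The weakly nucleophilic, chelated ring A OH adds to this risk. The fallback installs a leaving group and closes the same ring by copper catalysis. It sets out from 10: NBS (1 equiv, MeCN, 0 °C) should brominate the only free ring carbon to give 4-bromo-6-{[(tert-butyldimethylsilyl)oxy]methyl}-5,7-dihydroxyisobenzofuran-1(3H)-one F1. Steglich esterification of its 5-OH with acid 4 gives the 4-bromo analogue of the depside F2. An intramolecular Ullmann ether synthesis (CuI, N,N-dimethylglycine, Cs2CO3, 1,4-dioxane, 90 °C) then closes the dioxepinone ring, and the route is rejoined at 14.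

Step 5. Radical bromination of two unlike methyl groups may run unevenly. The shielded methyl between the acetates could under-react while the methyl next to the ester is brominated twice, leaving mixtures that are hard to separate. The fallback overshoots the oxidation level on purpose and corrects it by reduction. It sets out from 6: exhaustive bromination (NBS, 4.5 equiv, hν, PhCF3, reflux) should stop for steric reasons at methyl 2,4-diacetoxy-3,6-bis(dibromomethyl)benzoate F3. AgNO3 in aqueous acetone hydrolyses both gem-dibromides to methyl 2,4-diacetoxy-3,6-diformylbenzoate F4. NaBH4 (THF/MeOH, 0 °C) reduces both aldehydes, and the alkoxide next to the ester lactonises. The cold NaOH then HCl treatment used in step 6 removes the acetyl groups, and the route is rejoined at 9.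

Step 7. Silylation of the acidic 5-OH may compete with that of the primary alcohol, which is flanked on both sides, so that chemoselectivity is lost. The fallback protects everything and then releases only the phenols. It sets out from 9: TBSCl (3.5 equiv), imidazole, DMF, rt gives 5,7-bis[(tert-butyldimethylsilyl)oxy]-6-{[(tert-butyldimethylsilyl)oxy]methyl}isobenzofuran-1(3H)-one F5. KHF2 in MeOH at rt cleaves aryl silyl ethers selectively in the presence of alkyl silyl ethers, and the route is rejoined at 10.

Further compounds
F1 | step 9 | 4-bromo-6-{[(tert-butyldimethylsilyl)oxy]methyl}-5,7-dihydroxyisobenzofuran-1(3H)-one | O=C1OCc2c(Br)c(O)c(CO[Si](C)(C)C(C)(C)C)c(O)c21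
F2 | step 9 | 4-bromo analogue of depside 11 (Br on C6') | Cc1cc(OCc2ccccc2)c(C(=O)OCc2ccccc2)c(O)c1C(=O)Oc1c(Br)c2c(c(O)c1CO[Si](C)(C)C(C)(C)C)C(=O)OC2
F3 | step 5 | methyl 2,4-diacetoxy-3,6-bis(dibromomethyl)benzoate | COC(=O)c1c(C(Br)Br)cc(OC(C)=O)c(C(Br)Br)c1OC(C)=O
F4 | step 5 | methyl 2,4-diacetoxy-3,6-diformylbenzoate | COC(=O)c1c(C=O)cc(OC(C)=O)c(C=O)c1OC(C)=O
F5 | step 7 | 5,7-bis[(tert-butyldimethylsilyl)oxy]-6-{[(tert-butyldimethylsilyl)oxy]methyl}isobenzofuran-1(3H)-one | O=C1OCc2cc(O[Si](C)(C)C(C)(C)C)c(CO[Si](C)(C)C(C)(C)C)c(O[Si](C)(C)C(C)(C)C)c21
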